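At early times the product climbs, and the midnight run already shows 0.111 M at its first reading, 3.9 h.

| setting | midnight | dawn | winter | noon | autumn |
|---|---|---|---|---|---|
| substrate | 0.600 M | 0.300 M | 1.20 M | 0.600 M | 0.600 M |
| free catalyst | 0.0600 M | 0.0600 M | 0.0600 M | 0.0900 M | 0.0600 M |
| time |  |  |  |  | 110 h |

- midnight run (time / h: [product] / M): 3.9: 0.111; 7.7: 0.190; 12: 0.233; 15: 0.251; 19: 0.269; 23: 0.279; 27: 0.284
- dawn run (time / h: [product] / M): 3.9: 0.069; 7.7: 0.133; 12: 0.152; 15: 0.166; 19: 0.182; 23: 0.187; 27: 0.193
- winter run (time / h: [product] / M): 3.9: 0.166; 7.7: 0.253; 12: 0.310; 15: 0.327; 19: 0.360; 23: 0.376; 27: 0.373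
- noon run (time / h: [product] / M): 3.9: 0.189; 7.7: 0.288; 12: 0.326; 15: 0.338; 19: 0.346; 23: 0.357; 27: 0.352

(scatter of a reading: 0.005 M)

- Overall: substrate -> product, with free catalyst as catalyst.
- Constant volume, constant temperature.
- Bound and free are read together.
- An order is taken over about fifteen percent of the charge, up and down.

- apparent order in [free catalyst] of the starting rate, round the charge of the midnight run (the rate where two percent of its substrate have turned into product)
- apparent order in [substrate] of the starting rate, round the charge of the midnight run (the rate where two percent of its substrate have turned into product) (one fixed amount of product, the same in the runs compared)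
- product in the autumn run at 110 h, as a share of the substrate charged

We turn each run into one time. Take the gap between the last reading and the product at a given moment. The stopping time, a relaxation time, is the time in which that gap shrinks by a factor e. The second reading of the midnight run gives 6.96 h.

Now the ladder. Dawn gives 6.59 h and winter 6.79 h, although winter holds 4.00 times the substrate of dawn. The noon run, with more free catalyst, is the fastest rung at 4.52 h. The first reading comes earlier than any of these stopping times.

Next comes the last reading of the midnight run, at 27 h. There the gap is down to 2.07 % of its start, so we put the final level at 0.290 M. That is less than the 0.600 M charged.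

The top rung is the autumn run, which has the charges of midnight. Its 110 h are 15.8 stopping times, so we expect it at that level, 48.3 % of its charge.

The forecast sits a little higher, with 49.5 %, a free-catalyst order of 1.45 and a substrate order of 0.6, and it reads the plateaus thus: “The catalyst is probably being lost.”

The flask gives 48.4 %, with orders of 1.1 in free catalyst and 0.58 in substrate.

    free catalyst + substrate ⇌ catalyst-substrate complex (3.028 M⁻¹ h⁻¹, 0.3017 h⁻¹)
    catalyst-substrate complex → product + free catalyst (2.531 h⁻¹)
    free catalyst + impurity → spent catalyst
    2 substrate → homo dimer (0.2185 M⁻¹ h⁻¹)

The autumn run stops short because substrate turns into homo dimer: without that step it reaches >99.9 % instead of 48.4 %. By that step alone, the autumn charge has a first half-life of 3.81 h, shorter than the stopping time of 6.96 h. In the winter run, a stopping time of 6.79 h puts the product at a quarter of the substrate charged at 11.1 h, and that run reaches it at 10.9 h.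

The numbers in the tables come from a simulation for an exercise; the scatter is artificial.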